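**Retrosynthetic overview**
- The ten-membered ring is formed last, by a two-fold decarboxylative radical vinylation that joins a bis-(Z)-vinyl iodide (14) to a C2-symmetric 1,3-dioxane-4,6-dicarboxylate (20). Both vinyl–carbinol bonds of the anti-1,3-diol are made in this step through 1,3-dioxan-4-yl radicals.
- The bis-vinyl iodide comes from a cis-fused cyclopentene lactone (11) by ozonolysis and double iodo-olefination. The cyclopentene is a template that fixes the all-cis lactone / ring-fusion / angelate triad.
- 11 comes from the Grieco lactone by epoxidation on the concave face, selenium-mediated epoxide-to-allylic-alcohol transposition and angeloylation. The lactone ring is therefore formed first (Baeyer–Villiger oxidation of cyclobutanone 1).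
- The dicarboxylate comes from (S)-4-hydroxycyclopent-2-enone by directed anti reduction, ozonolysis to the diester, benzylidene acetal formation and saponification.
- After ring closure: α-methylenation of the lactone, then acetal cleavage.

Assumption: (1R,5S)-bicyclo[3.2.0]hept-2-en-6-one and (S)-4-hydroxycyclopent-2-en-1-one are taken as commercially available in enantiopure form. "Endo" below means on the concave face, cis to the lactone ring.

**Step 1**
Reactants: 1 (1R,5S)-bicyclo[3.2.0]hept-2-en-6-one
Product: 2 (1S,5R)-2-oxabicyclo[3.3.0]oct-6-en-3-one (Grieco lactone)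
Conditions: 30% aq. H2O2, AcOH, 0 °C → rt
Reagents that add atoms: hydrogen peroxide, OO
Why: Baeyer–Villiger oxidation of the strained cyclobutanone, in which the more substituted ring-fusion carbon migrates with retention, so the cis fusion and both stereocenters of 1 pass unchanged into the lactone.

**Step 2**
Reactants: 2 (1S,5R)-2-oxabicyclo[3.3.0]oct-6-en-3-one
Product: 4 6,7-endo-epoxy-2-oxabicyclo[3.3.0]octan-3-one, via bromohydrin 3 (not isolated)
Conditions: NBS, DME/H2O (3:1), 0 °C; then K2CO3, rt
Reagents that add atoms: water, O (epoxide oxygen); N-bromosuccinimide, O=C1CCC(=O)N1Br (bromine present only in 3)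
Why: bromohydrin formation followed by Williamson closure: the bromonium ion forms on the open convex face, water opens it from the concave face, and SN2 closure at the C–Br carbon therefore places the oxirane oxygen on the concave face, cis to the lactone ring.

**Step 3**
Reactants: 4 6,7-endo-epoxy-2-oxabicyclo[3.3.0]octan-3-one
Product: 8 (3aR,4R,6aS)-4-hydroxy-3,3a,4,6a-tetrahydro-2H-cyclopenta[b]furan-2-one (hydroxyl cis to the lactone ring), via silyloxy selenide 5 (not isolated), via selenoxide 6 (not isolated), via silyl ether 7 (not isolated)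
Conditions: PhSeSiMe3, ZnI2 (5 mol %), CH2Cl2, 0 °C → rt; 30% aq. H2O2, pyridine, 0 °C → rt; aq. citric acid
Reagents that add atoms: trimethyl(phenylselanyl)silane, C[Si](C)(C)[Se]c1ccccc1 (present only in 5 to 7); hydrogen peroxide, OO (selenoxide oxygen of 6 only)
Why: Lewis-acid-assisted SN2 opening of the epoxide by selenium at the less hindered carbon remote from the ring fusion and from the convex face, then selenoxide syn-elimination away from oxygen (epoxide-to-allylic-alcohol transposition), which leaves the concave C–O bond intact and gives the all-cis allylic alcohol under base-free conditions that cannot open and re-close the lactone.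

**Step 4**
Reactants: 8 (3aR,4R,6aS)-4-hydroxy-3,3a,4,6a-tetrahydro-2H-cyclopenta[b]furan-2-one; 9 angelic acid, (Z)-2-methylbut-2-enoic acid
Product: 11 6-endo-angeloyloxy-2-oxabicyclo[3.3.0]oct-7-en-3-one, via mixed anhydride 10 (not isolated)
Conditions: 9, 2,4,6-Cl3C6H2COCl, Et3N, toluene, rt; then 8, toluene, 70 °C
Reagents that add atoms: 2,4,6-trichlorobenzoyl chloride, O=C(Cl)c1c(Cl)cc(Cl)cc1Cl (present only in 10)
Why: Yamaguchi esterification through the mixed anhydride, which acylates the hydroxyl without touching its C–O bond (configuration retained) and, run without DMAP, keeps the (Z)-geometry of the angelate.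

**Step 5**
Reactants: 11 6-endo-angeloyloxy-2-oxabicyclo[3.3.0]oct-7-en-3-one
Product: 13 cis-5-formyl-4-[1-(angeloyloxy)-2-oxoethyl]dihydrofuran-2(3H)-one (dialdehyde), via ozonide 12 (not isolated)
Conditions: O3, CH2Cl2, −78 °C (Sudan Red 7B endpoint); PPh3, −78 °C → rt
Reagents that add atoms: ozone, [O-][O+]=O
Why: ozonolysis with reductive work-up, in which the strained electron-rich cis-cyclopentene reacts much faster than the electron-poor trisubstituted angelate alkene when ozone is titrated to the indicator endpoint, and none of the three stereocenters is touched.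

**Step 6**
Reactants: 13 cis-5-formyl-4-[1-(angeloyloxy)-2-oxoethyl]dihydrofuran-2(3H)-one
Product: 14 cis-5-[(Z)-2-iodoprop-1-enyl]-4-[(Z)-1-(angeloyloxy)-3-iodobut-2-enyl]dihydrofuran-2(3H)-one (bis-vinyl iodide)
Conditions: Ph3P(Et)I, n-BuLi, THF, rt; I2, −78 °C; NaN(SiMe3)2, −20 °C; then 13, −78 → −20 °C
Reagents that add atoms: ethyltriphenylphosphonium iodide, CC[P+](c1ccccc1)(c1ccccc1)c1ccccc1.[I-]; iodine, [I][I]
Why: two-fold Stork–Zhao-type Wittig olefination with the α-iodoethylidene ylide, whose kinetic oxaphosphetane formation at low temperature places iodine cis to the chain, so both alkenes are (Z)-2-iodoalkenes and the α-oxygenated stereocenters are not epimerised.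

**Step 7**
Reactants: 15 (S)-4-hydroxycyclopent-2-en-1-one
Product: 16 (1S,3S)-cyclopent-4-ene-1,3-diol (trans)
Conditions: Me4NBH(OAc)3, MeCN/AcOH (1:1), −25 °C
Reagents that add atoms: none
Why: hydroxyl-directed reduction of Evans–Saksena type, in which the acetoxyborohydride binds to the existing hydroxyl and delivers hydride to the same face of the ketone, so the new hydroxyl is trans and no conjugate reduction occurs.

**Step 8**
Reactants: 16 (1S,3S)-cyclopent-4-ene-1,3-diol
Product: 18 dimethyl (2S,4S)-2,4-dihydroxypentanedioate, via hydroperoxy acetal 17 (not isolated)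
Conditions: O3, NaOH (2.5 M in MeOH), CH2Cl2, −78 °C
Reagents that add atoms: ozone, [O-][O+]=O; methanol, CO
Why: ozonolysis in basic methanol, which turns each alkene carbon directly into a methyl ester (methanol capture of the carbonyl oxide and ozone oxidation of the hemiacetal) without involving the two carbinol centers.

**Step 9**
Reactants: 18 dimethyl (2S,4S)-2,4-dihydroxypentanedioate
Product: 19 dimethyl (4S,6S)-2-phenyl-1,3-dioxane-4,6-dicarboxylate
Conditions: PhCH(OMe)2, CSA (5 mol %), CH2Cl2, 4 Å MS, rt
Reagents that add atoms: benzaldehyde dimethyl acetal, COC(OC)c1ccccc1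
Why: acid-catalysed transacetalisation to the six-membered benzylidene acetal (phenyl equatorial), which changes no stereocenter and creates none, because the acetal carbon carries two identical arms in this C2-symmetric diester.

**Step 10**
Reactants: 19 dimethyl (4S,6S)-2-phenyl-1,3-dioxane-4,6-dicarboxylate
Product: 20 dicesium (4S,6S)-2-phenyl-1,3-dioxane-4,6-dicarboxylate
Conditions: CsOH·H2O (2.0 equiv), THF/H2O (3:1), 0 °C; freeze-dry
Reagents that add atoms: cesium hydroxide (CsOH), [Cs+].[OH-]
Why: saponification, where hydroxide attack at the acyl carbon is much faster than α-deprotonation so the trans arrangement survives, and the salt is used as such because the free diacid would cleave its own acetal.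

**Step 11** (key step)
Reactants: 14 bis-vinyl iodide; 20 dicesium (4S,6S)-2-phenyl-1,3-dioxane-4,6-dicarboxylate
Product: 22 macrocyclic benzylidene-protected lactone (ten-membered ring closed; lactone α-carbon still CH2), via monocoupled carboxylate 21 (not isolated)
Conditions: Ir[dF(CF3)ppy]2(dtbbpy)PF6 (5 mol %), NiCl2(dme) (40 mol %), dtbbpy (45 mol %), DMSO, 2 mM (14 and 20 added over 12 h), 450 nm LEDs, 25 °C
Reagents that add atoms: none
Why: Proposed new method: two successive photoredox/nickel decarboxylative vinylations run as one ring-stitching event, in which the excited trivalent iridium complex oxidises a cesium carboxylate, loss of CO2 gives a 1,3-dioxan-4-yl (α-oxy) radical, this is captured by the vinyl–nickel species formed by oxidative addition of zerovalent nickel into a (Z)-vinyl iodide, and reductive elimination forms the vinyl–carbinol bond with retention of alkene geometry (first bond intermolecular, second closing the ten-membered ring); in the chair with equatorial phenyl each radical is trapped trans to the substituent on the other ring carbon (axial anomeric-type attack when that group is equatorial, equatorial attack when it is axial and a 1,3-diaxial clash would result), so each carboxylate is replaced with retention and the (S,S)-anti arrangement of 20 is relayed to both new carbinol centers, the closest known reactions being the dual-catalytic decarboxylative vinylation of α-oxy acids with vinyl iodides and the axial-selective couplings of glycosyl and 4-dioxanyl radicals.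

**Step 12**
Reactants: 22 macrocyclic benzylidene-protected lactone
Product: 26 benzylidene acetal of the target (α-methylene lactone), via lithium enolate 23 (not isolated), via Mannich base 24 (not isolated), via ammonium iodide 25 (not isolated)
Conditions: LiN(SiMe3)2 (1.1 equiv), THF, −78 °C; (CH2=NMe2)I, −78 → 0 °C; MeI, CH2Cl2/MeOH, rt; aq. NaHCO3, rt
Reagents that add atoms: N,N-dimethylmethyleneiminium iodide, C=[N+](C)C.[I-]; LiN(SiMe3)2, [Li+].C[Si](C)(C)[N-][Si](C)(C)C (lithium present only in 23); iodomethane, CI (present only in 25)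
Why: Mannich-type α-methylenation (enolate aminomethylation, quaternisation, E1cB elimination), which relies on the lactone α-CH2 being deprotonated by the bulky silylamide faster than the γ-hydrogens of the angelate and touches no stereocenter.

**Step 13**
Reactants: 26 benzylidene acetal of the target
Product: 27 CNP0152559.4 (target)
Conditions: AcOH/H2O/THF (3:1:1), 45 °C
Reagents that add atoms: none
Why: mild acid hydrolysis of the strained trans-fused benzylidene acetal, which breaks only the acetal C–O bonds and leaves the allylic carbinol configurations, the angelate and the α-methylene lactone intact.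

**Compound list**
1 | (1R,5S)-bicyclo[3.2.0]hept-2-en-6-one | O=C1C[C@@H]2C=CC[C@@H]21 | starting material
2 | (1S,5R)-2-oxabicyclo[3.3.0]oct-6-en-3-one (Grieco lactone) | O=C1C[C@@H]2C=CC[C@@H]2O1 | intermediate
3 | 6-exo-bromo-7-endo-hydroxy-2-oxabicyclo[3.3.0]octan-3-one (bromohydrin) | O=C1C[C@@H]2[C@@H](Br)[C@H](O)C[C@@H]2O1 | intermediate (not isolated)
4 | 6,7-endo-epoxy-2-oxabicyclo[3.3.0]octan-3-one (oxirane oxygen cis to the lactone ring) | O=C1C[C@@H]2[C@@H]3O[C@@H]3C[C@@H]2O1 | intermediate
5 | 7-exo-phenylselanyl-6-endo-trimethylsilyloxy-2-oxabicyclo[3.3.0]octan-3-one | O=C1C[C@@H]2[C@H](O[Si](C)(C)C)[C@@H]([Se]c3ccccc3)C[C@@H]2O1 | intermediate (not isolated)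
6 | selenoxide of 5 | O=C1C[C@@H]2[C@H](O[Si](C)(C)C)[C@@H]([Se](=O)c3ccccc3)C[C@@H]2O1 | intermediate (not isolated)
7 | 6-endo-trimethylsilyloxy-2-oxabicyclo[3.3.0]oct-7-en-3-one | O=C1C[C@@H]2[C@H](O[Si](C)(C)C)C=C[C@@H]2O1 | intermediate (not isolated)
8 | (3aR,4R,6aS)-4-hydroxy-3,3a,4,6a-tetrahydro-2H-cyclopenta[b]furan-2-one (OH, lactone O and lactone CH2 all on one face) | O=C1C[C@@H]2[C@H](O)C=C[C@@H]2O1 | intermediate
9 | angelic acid, (Z)-2-methylbut-2-enoic acid | C/C=C(/C)C(=O)O | starting material
10 | angelic 2,4,6-trichlorobenzoic anhydride | C/C=C(/C)C(=O)OC(=O)c1c(Cl)cc(Cl)cc1Cl | intermediate (not isolated)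
11 | 6-endo-angeloyloxy-2-oxabicyclo[3.3.0]oct-7-en-3-one (angelate of 8) | O=C1C[C@@H]2[C@H](OC(=O)/C(C)=C\C)C=C[C@@H]2O1 | intermediate
12 | ozonide (1,2,4-trioxolane) of 11 | O=C1C[C@@H]2[C@H](OC(=O)/C(C)=C\C)C3OOC(O3)[C@@H]2O1 | intermediate (not isolated)
13 | cis-5-formyl-4-[1-(angeloyloxy)-2-oxoethyl]dihydrofuran-2(3H)-one, configurations as in 11 | O=C1C[C@H]([C@H](OC(=O)/C(C)=C\C)C=O)[C@H](C=O)O1 | intermediate
14 | cis-5-[(Z)-2-iodoprop-1-enyl]-4-[(Z)-1-(angeloyloxy)-3-iodobut-2-enyl]dihydrofuran-2(3H)-one, configurations as in 11 | O=C1C[C@H]([C@H](OC(=O)/C(C)=C\C)/C=C(/C)I)[C@H](/C=C(/C)I)O1 | intermediate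
15 | (S)-4-hydroxycyclopent-2-en-1-one | O=C1C[C@H](O)C=C1 | starting material
16 | (1S,3S)-cyclopent-4-ene-1,3-diol | O[C@H]1C[C@H](O)C=C1 | intermediate
17 | (2S,4S)-2,4-dihydroxy-5-hydroperoxy-5-methoxypentanal | COC(OO)[C@@H](O)C[C@H](O)C=O | intermediate (not isolated)
18 | dimethyl (2S,4S)-2,4-dihydroxypentanedioate | COC(=O)[C@@H](O)C[C@H](O)C(=O)OC | intermediate
19 | dimethyl (4S,6S)-2-phenyl-1,3-dioxane-4,6-dicarboxylate | COC(=O)[C@@H]1C[C@H](OC(c2ccccc2)O1)C(=O)OC | intermediate
20 | dicesium (4S,6S)-2-phenyl-1,3-dioxane-4,6-dicarboxylate | [Cs+].[Cs+].[O-]C(=O)[C@@H]1C[C@H](OC(c2ccccc2)O1)C([O-])=O | intermediate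
21 | monocoupled cesium carboxylate (one vinyl iodide of 14 joined to the dioxane; shown for coupling at the lactone-side alkene, the regioisomer converges; acetal carbon either configuration) | O=C1C[C@H]([C@H](OC(=O)/C(C)=C\C)/C=C(/C)I)[C@H](/C=C(/C)[C@@H]2C[C@H](OC(c3ccccc3)O2)C([O-])=O)O1.[Cs+] | intermediate (not isolated)
22 | macrocyclic lactone: ten-membered carbocycle with two (Z)-trisubstituted alkenes, anti-diol as benzylidene acetal (acetal carbon either configuration), cis-fused saturated γ-lactone, angelate | C1C(=O)O[C@H]2/C=C(/C)[C@@H]3C[C@H](OC(c4ccccc4)O3)/C(C)=C\[C@@H](OC(=O)/C(C)=C\C)[C@@H]12 | intermediate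
23 | lithium enolate of 22 | C1=C([O-])O[C@H]2/C=C(/C)[C@@H]3C[C@H](OC(c4ccccc4)O3)/C(C)=C\[C@@H](OC(=O)/C(C)=C\C)[C@@H]12.[Li+] | intermediate (not isolated)
24 | α-(dimethylaminomethyl) lactone (Mannich base) | CN(C)CC1C(=O)O[C@H]2/C=C(/C)[C@@H]3C[C@H](OC(c4ccccc4)O3)/C(C)=C\[C@@H](OC(=O)/C(C)=C\C)[C@@H]12 | intermediate (not isolated)
25 | trimethylammonium iodide of 24 | C[N+](C)(C)CC1C(=O)O[C@H]2/C=C(/C)[C@@H]3C[C@H](OC(c4ccccc4)O3)/C(C)=C\[C@@H](OC(=O)/C(C)=C\C)[C@@H]12.[I-] | intermediate (not isolated)
26 | benzylidene acetal of the target (α-methylene lactone) | C=C1C(=O)O[C@H]2/C=C(/C)[C@@H]3C[C@H](OC(c4ccccc4)O3)/C(C)=C\[C@@H](OC(=O)/C(C)=C\C)[C@@H]12 | intermediate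
27 | CNP0152559.4: lactone carbinol S, ring-fusion carbon S, angelate carbinol R, both diol carbinols S, both ring alkenes Z | C=C1C(=O)O[C@H]2/C=C(/C)[C@@H](O)C[C@H](O)/C(C)=C\[C@@H](OC(=O)/C(C)=C\C)[C@@H]12 | target

**Totals**
Total step count: 13.
Longest linear sequence: 9 steps (steps 1–6, then 11–13). The dicarboxylate branch is steps 7–10.

**The three steps most likely to fail**

Step 11. Both partners are bifunctional, so oligomers can win over the ring, and the trans selectivity of the second, ring-closing capture is not proven. The fallback sets out from 19 and 14 and makes the two bonds one at a time with differentiated ends. Partial saponification of 19 with one equivalent of CsOH gives the half-ester cesium salt F1. This is coupled under the same dual catalysis at normal concentration with an excess of 14 (recovered), giving the monovinylated methyl ester F2. Selective hydrolysis of the methyl ester with Me3SnOH (1,2-dichloroethane, 70 °C) gives the seco-acid F3. Its cesium salt (Cs2CO3) is 21, where the fallback comes back to the route. 21 is then closed to 22 as a purely intramolecular event at 1 mM.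

Step 6. A double iodo-olefination of a sensitive α-oxygenated dialdehyde may give low yield or mixed geometry. The fallback sets out from 13. Dibromo-olefination of both aldehydes (CBr4, PPh3, 2,6-lutidine, CH2Cl2, 0 °C) gives the bis(1,1-dibromoalkene) F4. Negishi coupling with MeZnCl (Pd(PPh3)4, THF, rt) replaces only the bromine trans to the chain and gives the bis[(Z)-2-bromoalkene] F5. F5 takes the place of 14 in step 11 (vinyl bromides are competent partners), and the fallback comes back to the route at 22.

Step 3. Selenium may open the epoxide at the carbon next to the ring fusion, which after elimination gives the wrong allylic alcohol. The fallback sets out from 4 and removes the regiochemical question. Treatment with Et2Al(NC9H18) (diethylaluminium 2,2,6,6-tetramethylpiperidide, 2.5 equiv, toluene, 0 °C) first converts the lactone into its diethylaluminium enolate F6, which shields it. The amide then isomerises the epoxide by syn-elimination through a cyclic transition state. Only the CH2 group has a hydrogen on the same face as the oxirane oxygen (the ring-fusion hydrogen is on the other face), so only the C–O bond next to the CH2 group breaks. Cold aqueous citric acid work-up gives 8, where the fallback comes back to the route.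

**Further compounds**
F1 | step 11 | cesium (4S,6S)-6-(methoxycarbonyl)-2-phenyl-1,3-dioxane-4-carboxylate | [Cs+].[O-]C(=O)[C@@H]1C[C@H](OC(c2ccccc2)O1)C(=O)OC
F2 | step 11 | monovinylated methyl ester (methyl ester analogue of 21) | O=C1C[C@H]([C@H](OC(=O)/C(C)=C\C)/C=C(/C)I)[C@H](/C=C(/C)[C@@H]2C[C@H](OC(c3ccccc3)O2)C(=O)OC)O1
F3 | step 11 | seco-acid (free acid of 21) | O=C1C[C@H]([C@H](OC(=O)/C(C)=C\C)/C=C(/C)I)[C@H](/C=C(/C)[C@@H]2C[C@H](OC(c3ccccc3)O2)C(=O)O)O1
F4 | step 6 | bis(1,1-dibromoalkene) from 13 | O=C1C[C@H]([C@H](OC(=O)/C(C)=C\C)C=C(Br)Br)[C@H](C=C(Br)Br)O1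
F5 | step 6 | bis[(Z)-2-bromoalkene] analogue of 14 | O=C1C[C@H]([C@H](OC(=O)/C(C)=C\C)/C=C(/C)Br)[C@H](/C=C(/C)Br)O1
F6 | step 3 | diethylaluminium enolate of 4 | CC[Al](CC)OC1=C[C@@H]2[C@@H]3O[C@@H]3C[C@@H]2O1
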